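(Its constants were chosen freely; the run is a simulation.)

Start from late times: reckon the most target the charge can give, and whether the time allowed reaches it. The two flasks, noon and dusk, differ in free base.

| setting | noon | dusk |
|---|---|---|
| electrophile | 0.018 M | 0.018 M |
| free base | 0.0140 M | 0.0290 M |
| protonated nucleophile | 0.0162 M | 0.0162 M |
| time | 3.0 h | 3.0 h |

    acid set free + free base ⇌ salt of the base (K1 = 2.7 × 10⁵ /M, k1 = 6.53 /M/s)
    electrophile → decomposition product (k2 = 3.30 × 10⁻⁶ /s)
    nucleophile + acid set free ⇌ protonated nucleophile, settled at all times (K3 = 1.7 × 10⁵ /M)
    acid set free → by-product carried off (k4 = 0.0786 /s)
    electrophile + nucleophile → acid set free + target (k5 = 2.26 /M/s)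

1. part of the electrophile that has reacted at the end, noon
2. part of the electrophile that has reacted at the end, dusk
3. what raising the concentration of free base from its lowest to its highest value here does to the part of the electrophile that has reacted (changes below 5 percentage points count as none) (it rises / no change / it falls)

My own reckoning starts from the ceiling. One nucleophile turns one electrophile into target, so the nucleophile is the limiting reagent, and the ceiling f is protonated nucleophile charged over electrophile charged, 90.0 %. The correction is the decay of the unpartnered electrophile over the run, 0.356 % of the charge, far less than the ceiling. That gives 90.4 % for both flasks, and no change, if the run gets there in time.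

Nucleophile comes free as acid leaves, and each target costs two acids removed: the one that freed the nucleophile and the one the reaction sets free. Let s be the rate constant of acid removal, carrying-off plus capture by free base, 0.170 /s at the noon start. With acid steady and protonation at balance, the target rate r grows as the square root of s times electrophile times protonated nucleophile. At the noon start r is 1.82 × 10⁻⁵ M/s, a pace that would use the nucleophile in τ = 0.248 h.

Once 0.5 of the nucleophile is used, its own fall multiplies r by 0.707 and the electrophile's by 0.742. Dropping capture by free base from s multiplies the noon r by 0.680. Summed over the run with carrying-off as the slow case, these stretch τ by 5.64, to 1.40 h. Free base cancels from that figure, so it serves dusk too, and it is shorter than the 3.0 h allowed.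

The forecast says 90.8 % for noon, 90.7 % for dusk and no change, 0.40 percentage points above my noon figure, holding that “extra base speeds the approach but leaves the final figure essentially unchanged”.

The simulation gives 90.6 % for noon, 90.6 % for dusk and no change, a change of −0.056 points.

In noon the electrophile's half-life by reaction with nucleophile at 0.258 h is 0.26 h, short against 3.0 h, while by its own decay it is 58 h, long against the run, and at 3.00 h target stands at 90.0 % of the electrophile charged, against a ceiling of 90.0 %, with 0.632 % as decomposition product. One more flask, like noon but charged with 0.0065 M of protonated nucleophile, has a ceiling of 36.1 %, or 38.4 % with the correction, and it ends with target at 36.1 % and 38.4 % of its electrophile reacted.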